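The carbocycle (C4a–C5–C6–C7–C8–C8a) is disconnected at the C6–C7 acyloin bond, C6 becoming an aldehyde and C7 a methyl ketone. The key step is a carbene-catalysed intramolecular crossed benzoin reaction: polarity reversal makes C6 the nucleophile toward the C7 carbonyl, closing the ring and creating the C7 tertiary carbinol in one operation. The step exploits the 1,6-relationship of C6 and C7 and the cis C4a=C5 alkene. Its precursor is a lactol whose ring oxygen (the future O2) is still bound to C6: this temporary pyran, derived from tetrahydropyran-4-one, masks the aldehyde, fixes the alkene geometry, and is later exchanged for the O2–C3 pyran by gold catalysis.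

Key step: step 13

Remark on numbering: C1, O2, C3, C4, C4a, C5–C8 and C8a follow the isochromene numbering of the target; primed numbers belong to the tetrahydrofuran ring.
Remark (assumption): 1 is taken as a commercial material (the dimethyl ketal of methyl pyruvate).

Step 1
Reactants: 1 methyl 2,2-dimethoxypropanoate
Product: 2 2,2-dimethoxypropanal
Conditions: i-Bu2AlH, CH2Cl2, −78 °C; aqueous KNaC4H4O6 work-up
Reagents that add atoms: none
Why: Low-temperature i-Bu2AlH reduction of an α,α-dialkoxy ester stops at the chelated aluminium hemiacetal, which releases the aldehyde only on work-up; no stereocentre is involved.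

Step 2
Reactants: 2 2,2-dimethoxypropanal; 3 tetrahydro-4H-pyran-4-one
Product: 4 (S)-3-[(R)-1-hydroxy-2,2-dimethoxypropyl]tetrahydro-4H-pyran-4-one
Conditions: L-proline (30 mol%), DMSO, rt, 3 in excess
Reagents that add atoms: none
Why: Proline-catalysed direct aldol reaction: the enamine of 3 adds to the non-enolisable, inductively activated aldehyde 2 through the hydrogen-bonded chair transition state, which should give the anti adduct with the (S) α-carbon (later C8a) and the (R) carbinol (later C8).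

Step 3
Reactants: 4 (S)-3-[(R)-1-hydroxy-2,2-dimethoxypropyl]tetrahydro-4H-pyran-4-one
Product: 5 (S)-3-[(R)-1-(tert-butyldimethylsilyloxy)-2,2-dimethoxypropyl]tetrahydro-4H-pyran-4-one
Conditions: TBSOTf, 2,6-lutidine, CH2Cl2, −78 to 0 °C
Reagents that add atoms: tert-butyldimethylsilyl trifluoromethanesulfonate, CC(C)(C)[Si](C)(C)OS(=O)(=O)C(F)(F)F
Why: Silyl ether formation with the silyl triflate at low temperature outruns ketal activation, and the ether later blocks acyloin isomerisation and retro-benzoin cleavage at C7–C8; no stereocentre is touched.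

Step 4
Reactants: 5 (S)-3-[(R)-1-(tert-butyldimethylsilyloxy)-2,2-dimethoxypropyl]tetrahydro-4H-pyran-4-one
Product: 7 (S)-3-[(R)-1-(tert-butyldimethylsilyloxy)-2,2-dimethoxypropyl]-2,3-dihydro-4H-pyran-4-one, via trimethylsilyl enol ether 6 (not isolated)
Conditions: LiN(i-Pr)2, Me3SiCl, THF, −78 °C; then Pd(OAc)2, MeCN, rt
Reagents that add atoms: none
Why: Kinetic deprotonation at the unsubstituted α-methylene (C5) and Saegusa–Ito oxidation of the silyl enol ether give the vinylogous ester, which raises C6 to the aldehyde oxidation level while leaving the C8a centre unenolised.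

Step 5
Reactants: 2 2,2-dimethoxypropanal; 8 cis-2-butene
Product: 9 (3R,4S)-2,2-dimethoxy-4-methylhex-5-en-3-ol
Conditions: 8, n-BuLi, KOt-Bu, THF, −78 to −45 °C; (+)-Ipc2BOMe [from (−)-α-pinene], −78 °C; BF3·OEt2; then 2, −78 °C; NaOH, H2O2
Reagents that add atoms: none
Why: Brown crotylboration: the (Z)-crotylborane made in the flask reacts through a closed chair transition state, so the Z geometry gives the syn adduct and the isopinocampheyl groups derived from (−)-α-pinene should direct the crotyl group to the re face of 2, giving 3R,4S (later C2' and C3').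

Step 6
Reactants: 9 (3R,4S)-2,2-dimethoxy-4-methylhex-5-en-3-ol
Product: 10 (3S,4R)-5,5-dimethoxy-3-methylhexane-1,4-diol
Conditions: 9-BBN, THF, 0 °C to rt; then NaOH, H2O2
Reagents that add atoms: hydrogen peroxide, OO
Why: Anti-Markovnikov hydroboration of the terminal alkene and oxidative work-up give the primary alcohol without touching the stereocentres.

Step 7
Reactants: 10 (3S,4R)-5,5-dimethoxy-3-methylhexane-1,4-diol
Product: 12 (2R,3S)-2-(1,1-dimethoxyethyl)-3-methyltetrahydrofuran, via primary tosylate 11 (not isolated)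
Conditions: TsCl, Et3N, DMAP (cat.), CH2Cl2, 0 °C; then KOt-Bu, THF, 0 °C to rt
Reagents that add atoms: none
Why: Selective sulfonylation of the primary hydroxyl followed by intramolecular Williamson etherification (5-exo-tet) through the secondary alkoxide retains both stereocentres, so the syn relationship becomes the 2,3-cis tetrahydrofuran.

Step 8
Reactants: 12 (2R,3S)-2-(1,1-dimethoxyethyl)-3-methyltetrahydrofuran
Product: 13 1-[(2R,3S)-3-methyltetrahydrofuran-2-yl]ethan-1-one
Conditions: 1 M HCl, THF, 0 °C, short reaction time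
Reagents that add atoms: water, O
Why: Acid-catalysed hydrolysis of the dimethyl ketal is much faster than acid-catalysed enolisation when run cold and briefly, so the epimerisable α-alkoxy centre C2' should survive.

Step 9
Reactants: 14 (E)-1,2-diiodoethene; 15 ethynyltrimethylsilane
Product: 16 (E)-(4-iodobut-3-en-1-yn-1-yl)trimethylsilane
Conditions: Pd(PPh3)4 (cat.), CuI (cat.), Et3N, THF, rt, 14 in excess
Reagents that add atoms: none
Why: Sonogashira coupling proceeds with retention of the E geometry, and the excess of diiodide suppresses double coupling.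

Step 10
Reactants: 13 1-[(2R,3S)-3-methyltetrahydrofuran-2-yl]ethan-1-one; 16 (E)-(4-iodobut-3-en-1-yn-1-yl)trimethylsilane
Product: 18 (R,E)-2-[(2R,3S)-3-methyltetrahydrofuran-2-yl]-6-(trimethylsilyl)hex-3-en-5-yn-2-ol, via alkenylmagnesium chloride 17 (not isolated)
Conditions: 16, i-PrMgCl·LiCl, THF, −20 °C; then 13, −78 to −40 °C; aqueous NH4Cl
Reagents that add atoms: none
Why: Iodine–magnesium exchange retains the alkene geometry, and the Grignard addition should follow the Cram chelate model: magnesium bridges the ring oxygen and the carbonyl oxygen and the alkenyl group attacks from the face of H-2', anti to C3', which gives the (R)-carbinol.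

Step 11
Reactants: 18 (R,E)-2-[(2R,3S)-3-methyltetrahydrofuran-2-yl]-6-(trimethylsilyl)hex-3-en-5-yn-2-ol
Product: 19 (R,E)-2-[(2R,3S)-3-methyltetrahydrofuran-2-yl]hex-3-en-5-yn-2-ol
Conditions: K2CO3, MeOH, rt
Reagents that add atoms: none
Why: Methanolysis of the alkynyl–silicon bond under mild base (protodesilylation) leaves the tertiary alcohol and the stereocentres untouched.

Step 12
Reactants: 7 (S)-3-[(R)-1-(tert-butyldimethylsilyloxy)-2,2-dimethoxypropyl]-2,3-dihydro-4H-pyran-4-one; 19 (R,E)-2-[(2R,3S)-3-methyltetrahydrofuran-2-yl]hex-3-en-5-yn-2-ol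
Product: 21 (5S)-5-[(R)-1-(tert-butyldimethylsilyloxy)-2-oxopropyl]-4-[(R,E)-5-hydroxy-5-((2R,3S)-3-methyltetrahydrofuran-2-yl)hex-3-en-1-yn-1-yl]-5,6-dihydro-2H-pyran-2-ol, via tertiary propargylic alcohol 20 (not isolated)
Conditions: 19, n-BuLi (2.1 equiv), THF, −78 °C; CeCl3; then 7, −78 to −20 °C; then 0.5 M HCl, THF, 0 °C to rt
Reagents that add atoms: water, O
Why: 1,2-Addition of the cerium acetylide to the vinylogous ester carbonyl is followed on acidification by a Stork–Danheiser-type allylic transposition through the cyclic oxocarbenium ion, water adding at C6 to give the lactol while the same acid hydrolyses the dimethyl ketal to the C7 methyl ketone; the ring holds the new C4a=C5 alkene cis and C8a is not touched.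

Step 13
Reactants: 21 (5S)-5-[(R)-1-(tert-butyldimethylsilyloxy)-2-oxopropyl]-4-[(R,E)-5-hydroxy-5-((2R,3S)-3-methyltetrahydrofuran-2-yl)hex-3-en-1-yn-1-yl]-5,6-dihydro-2H-pyran-2-ol
Product: 23 (4S,5R,6R)-5-(tert-butyldimethylsilyloxy)-6-hydroxy-4-(hydroxymethyl)-6-methyl-3-[(R,E)-5-hydroxy-5-((2R,3S)-3-methyltetrahydrofuran-2-yl)hex-3-en-1-yn-1-yl]cyclohex-2-en-1-one, via open-chain hydroxy enal 22 (not isolated)
Conditions: 2-(pentafluorophenyl)-6,7-dihydro-5H-pyrrolo[2,1-c][1,2,4]triazol-2-ium tetrafluoroborate (20 mol%), i-Pr2NEt (20 mol%), molecular sieves, CH2Cl2, 25 °C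
Reagents that add atoms: none
Why: The base opens lactol 21 to hydroxy enal 22 (formyl group cis to C8a), the triazolylidene adds to the C6 aldehyde, and the resulting Breslow intermediate, an acyl-anion equivalent at C6, attacks the C7 ketone; proton transfer and loss of the carbene release the α-ketol, so the lactol ring is exchanged for the carbocycle. The closest known reaction type is the carbene-catalysed intramolecular crossed aldehyde–ketone benzoin cyclisation of 2-(3-oxoalkyl)benzaldehydes to 2-hydroxy-2-alkyl-1-tetralones, with the ortho-disubstituted arene replaced here by the cis C4a=C5 alkene. The carbocycle (C4a, C5, C6, C7, C8, C8a) closes in a 6-(enolexo)-exo-trig mode. The new C7 stereocentre is controlled by the C8 silyloxy stereocentre: in the polar Felkin–Anh arrangement the C8–O bond lies anti to the incoming C6, and the tether through C8a places the ketone oxygen gauche to C8a and the methyl group on the side of H-8, which should put the C7 hydroxyl cis to the C8 oxygen (7R). The step needs acyl-anion reactivity at C6 to win over homoenolate and redox pathways through C4a and over retro-benzoin cleavage; the electron-poor N-pentafluorophenyl triazolium, the weak amine base under aprotic conditions, the fully substituted C4a, the six-membered intramolecular closure and the silyl ether on O-8 are meant to secure this, and the lactol offers only the cyclisable alkene geometry.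

Step 14
Reactants: 23 (4S,5R,6R)-5-(tert-butyldimethylsilyloxy)-6-hydroxy-4-(hydroxymethyl)-6-methyl-3-[(R,E)-5-hydroxy-5-((2R,3S)-3-methyltetrahydrofuran-2-yl)hex-3-en-1-yn-1-yl]cyclohex-2-en-1-one
Product: 24 (4S,5R,6R)-5,6-dihydroxy-4-(hydroxymethyl)-6-methyl-3-[(R,E)-5-hydroxy-5-((2R,3S)-3-methyltetrahydrofuran-2-yl)hex-3-en-1-yn-1-yl]cyclohex-2-en-1-one
Conditions: HF·pyridine, pyridine, THF, 0 °C to rt
Reagents that add atoms: none
Why: Fluoride cleaves the hindered secondary silyl ether under buffered, mildly acidic conditions that the ynenone, the α-ketol and the tertiary allylic alcohol should tolerate.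

Step 15
Reactants: 24 (4S,5R,6R)-5,6-dihydroxy-4-(hydroxymethyl)-6-methyl-3-[(R,E)-5-hydroxy-5-((2R,3S)-3-methyltetrahydrofuran-2-yl)hex-3-en-1-yn-1-yl]cyclohex-2-en-1-one
Product: 25 (7R,8R,8aS)-7,8-dihydroxy-3-[(R,E)-3-hydroxy-3-((2R,3S)-3-methyltetrahydrofuran-2-yl)but-1-en-1-yl]-7-methyl-1,7,8,8a-tetrahydro-6H-isochromen-6-one
Conditions: (Ph3P)AuNTf2 (5 mol%), CH2Cl2–THF, rt
Reagents that add atoms: none
Why: Gold-catalysed cycloisomerisation (6-endo-dig hydroalkoxylation): the π-activated alkyne is attacked by the primary C1 hydroxyl at C3, the carbon made electrophilic by conjugation with the enone and by the alkenyl substituent, and protodeauration at C4 gives the dienol ether, whereas closure by O-8 would need a bridgehead alkene.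

Step 16
Reactants: 25 (7R,8R,8aS)-7,8-dihydroxy-3-[(R,E)-3-hydroxy-3-((2R,3S)-3-methyltetrahydrofuran-2-yl)but-1-en-1-yl]-7-methyl-1,7,8,8a-tetrahydro-6H-isochromen-6-one
Product: 26 target
Conditions: N-chlorosuccinimide (1.0 equiv), CH2Cl2, 0 °C
Reagents that add atoms: N-chlorosuccinimide, O=C1CCC(=O)N1Cl
Why: Electrophilic chlorination should occur at C5, the α-carbon of the doubly vinylogous ester O2–C3=C4–C4a=C5–C6=O (the enolate-type terminus of the push–pull system), as is known for the halogenation of azaphilone chromophores; no stereocentre is affected.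

Compound list
1 | methyl 2,2-dimethoxypropanoate | COC(=O)C(C)(OC)OC | starting material
2 | 2,2-dimethoxypropanal | CC(OC)(OC)C=O | intermediate
3 | tetrahydro-4H-pyran-4-one | O=C1CCOCC1 | starting material
4 | (S)-3-[(R)-1-hydroxy-2,2-dimethoxypropyl]tetrahydro-4H-pyran-4-one | CC(OC)(OC)[C@H](O)[C@@H]1COCCC1=O | intermediate
5 | (S)-3-[(R)-1-(tert-butyldimethylsilyloxy)-2,2-dimethoxypropyl]tetrahydro-4H-pyran-4-one | CC(OC)(OC)[C@H](O[Si](C)(C)C(C)(C)C)[C@@H]1COCCC1=O | intermediate
6 | (S)-3-[(R)-1-(tert-butyldimethylsilyloxy)-2,2-dimethoxypropyl]-4-(trimethylsilyloxy)-3,6-dihydro-2H-pyran | CC(OC)(OC)[C@H](O[Si](C)(C)C(C)(C)C)[C@@H]1COCC=C1O[Si](C)(C)C | intermediate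
7 | (S)-3-[(R)-1-(tert-butyldimethylsilyloxy)-2,2-dimethoxypropyl]-2,3-dihydro-4H-pyran-4-one | CC(OC)(OC)[C@H](O[Si](C)(C)C(C)(C)C)[C@@H]1COC=CC1=O | intermediate
8 | cis-2-butene | C/C=C\C | starting material
9 | (3R,4S)-2,2-dimethoxy-4-methylhex-5-en-3-ol (syn) | CC(OC)(OC)[C@H](O)[C@@H](C)C=C | intermediate
10 | (3S,4R)-5,5-dimethoxy-3-methylhexane-1,4-diol | CC(OC)(OC)[C@H](O)[C@@H](C)CCO | intermediate
11 | (3S,4R)-4-hydroxy-5,5-dimethoxy-3-methylhexyl 4-methylbenzenesulfonate | CC(OC)(OC)[C@H](O)[C@@H](C)CCOS(=O)(=O)c1ccc(C)cc1 | intermediate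
12 | (2R,3S)-2-(1,1-dimethoxyethyl)-3-methyltetrahydrofuran (2,3-cis) | C[C@H]1CCO[C@H]1C(C)(OC)OC | intermediate
13 | 1-[(2R,3S)-3-methyltetrahydrofuran-2-yl]ethan-1-one | C[C@H]1CCO[C@H]1C(C)=O | intermediate
14 | (E)-1,2-diiodoethene | I/C=C/I | starting material
15 | ethynyltrimethylsilane | C#C[Si](C)(C)C | starting material
16 | (E)-(4-iodobut-3-en-1-yn-1-yl)trimethylsilane | C[Si](C)(C)C#C/C=C/I | intermediate
17 | [(E)-4-(trimethylsilyl)but-1-en-3-yn-1-yl]magnesium chloride | C[Si](C)(C)C#C/C=C/[Mg]Cl | intermediate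
18 | (R,E)-2-[(2R,3S)-3-methyltetrahydrofuran-2-yl]-6-(trimethylsilyl)hex-3-en-5-yn-2-ol | C[C@H]1CCO[C@H]1[C@](C)(O)/C=C/C#C[Si](C)(C)C | intermediate
19 | (R,E)-2-[(2R,3S)-3-methyltetrahydrofuran-2-yl]hex-3-en-5-yn-2-ol | C[C@H]1CCO[C@H]1[C@](C)(O)/C=C/C#C | intermediate
20 | (3S)-3-[(R)-1-(tert-butyldimethylsilyloxy)-2,2-dimethoxypropyl]-4-[(R,E)-5-hydroxy-5-((2R,3S)-3-methyltetrahydrofuran-2-yl)hex-3-en-1-yn-1-yl]-3,4-dihydro-2H-pyran-4-ol (both C4 epimers) | C[C@H]1CCO[C@H]1[C@](C)(O)/C=C/C#CC1(O)C=COC[C@H]1[C@@H](O[Si](C)(C)C(C)(C)C)C(C)(OC)OC | intermediate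
21 | (5S)-5-[(R)-1-(tert-butyldimethylsilyloxy)-2-oxopropyl]-4-[(R,E)-5-hydroxy-5-((2R,3S)-3-methyltetrahydrofuran-2-yl)hex-3-en-1-yn-1-yl]-5,6-dihydro-2H-pyran-2-ol (lactol, both C2 epimers) | C[C@H]1CCO[C@H]1[C@](C)(O)/C=C/C#CC1=CC(O)OC[C@H]1[C@@H](O[Si](C)(C)C(C)(C)C)C(C)=O | intermediate
22 | (2E,4S,5R)-5-(tert-butyldimethylsilyloxy)-4-(hydroxymethyl)-3-[(R,E)-5-hydroxy-5-((2R,3S)-3-methyltetrahydrofuran-2-yl)hex-3-en-1-yn-1-yl]-6-oxohept-2-enal (formyl group cis to C4 of the chain) | C[C@H]1CCO[C@H]1[C@](C)(O)/C=C/C#CC(=C/C=O)/[C@@H](CO)[C@@H](O[Si](C)(C)C(C)(C)C)C(C)=O | intermediate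
23 | (4S,5R,6R)-5-(tert-butyldimethylsilyloxy)-6-hydroxy-4-(hydroxymethyl)-6-methyl-3-[(R,E)-5-hydroxy-5-((2R,3S)-3-methyltetrahydrofuran-2-yl)hex-3-en-1-yn-1-yl]cyclohex-2-en-1-one | C[C@H]1CCO[C@H]1[C@](C)(O)/C=C/C#CC1=CC(=O)[C@](C)(O)[C@H](O[Si](C)(C)C(C)(C)C)[C@@H]1CO | intermediate
24 | (4S,5R,6R)-5,6-dihydroxy-4-(hydroxymethyl)-6-methyl-3-[(R,E)-5-hydroxy-5-((2R,3S)-3-methyltetrahydrofuran-2-yl)hex-3-en-1-yn-1-yl]cyclohex-2-en-1-one | C[C@H]1CCO[C@H]1[C@](C)(O)/C=C/C#CC1=CC(=O)[C@](C)(O)[C@H](O)[C@@H]1CO | intermediate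
25 | (7R,8R,8aS)-7,8-dihydroxy-3-[(R,E)-3-hydroxy-3-((2R,3S)-3-methyltetrahydrofuran-2-yl)but-1-en-1-yl]-7-methyl-1,7,8,8a-tetrahydro-6H-isochromen-6-one | C[C@H]1CCO[C@H]1[C@](C)(O)/C=C/C1=CC2=CC(=O)[C@](C)(O)[C@H](O)[C@@H]2CO1 | intermediate
26 | (7R,8R,8aS)-5-chloro-7,8-dihydroxy-3-[(R,E)-3-hydroxy-3-((2R,3S)-3-methyltetrahydrofuran-2-yl)but-1-en-1-yl]-7-methyl-1,7,8,8a-tetrahydro-6H-isochromen-6-one | C[C@H]1CCO[C@H]1[C@](C)(O)/C=C/C1=CC2=C(Cl)C(=O)[C@](C)(O)[C@H](O)[C@@H]2CO1 | target

Total step count: 16.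
Longest linear sequence: 12 steps (steps 1, 5, 6, 7, 8, 10, 11, 12, 13, 14, 15, 16).

Steps most likely to fail

Step 13. The carbene adduct may be diverted from acyl-anion addition into homoenolate protonation or redox acylation of the free C1 hydroxyl, or the C7 ketone may be attacked on the wrong face. Fallback: setting out from 21, a reductive pinacol cyclisation of the open keto-enal with SmI2 (THF, t-BuOH, −78 °C) should join C6 and C7, with both oxygens held on samarium, as the cis-diol (1S,4S,5R,6S)-5-(tert-butyldimethylsilyloxy)-4-(hydroxymethyl)-3-[(R,E)-5-hydroxy-5-((2R,3S)-3-methyltetrahydrofuran-2-yl)hex-3-en-1-yn-1-yl]-6-methylcyclohex-2-ene-1,6-diol F1. Chemoselective oxidation of its secondary allylic C6 carbinol with MnO2 (CH2Cl2) then returns to 23. The C6 configuration is erased, and the C7 configuration would again rest on the C8 silyloxy group.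

Step 12. The acid needed for transposition and ketal hydrolysis may ionise the tertiary allylic alcohol of the side chain or cleave the silyl ether before the ketal is gone, and the hindered carbonyl may be enolised instead of attacked. Fallback: the acid step is moved ahead of the fragment union. Setting out from 7, addition of ethynylmagnesium bromide (CeCl3, THF) and the same acid treatment should give (5S)-5-[(R)-1-(tert-butyldimethylsilyloxy)-2-oxopropyl]-4-ethynyl-5,6-dihydro-2H-pyran-2-ol F2. Setting out from 13, chelation-controlled addition of (E)-2-(tributylstannyl)vinyllithium (from (E)-1,2-bis(tributylstannyl)ethene and n-BuLi, with MgBr2·OEt2) should give (R,E)-2-[(2R,3S)-3-methyltetrahydrofuran-2-yl]-4-(tributylstannyl)but-3-en-2-ol F3, and iododestannylation (I2, CH2Cl2, 0 °C) gives (R,E)-4-iodo-2-[(2R,3S)-3-methyltetrahydrofuran-2-yl]but-3-en-2-ol F4. Sonogashira coupling of F2 with F4 (PdCl2(PPh3)2, CuI, Et3N, THF) returns to 21.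

Step 15. Gold activation may lead to competing 5-exo closure onto C4 or to ionisation of the tertiary allylic alcohol instead of 6-endo attack at C3. Fallback: setting out from 24, conjugate addition of diethylamine (EtOH, rt) to the ynenone should give the dienaminone (4S,5R,6R)-3-[(3E,5R)-2-(diethylamino)-5-hydroxy-5-((2R,3S)-3-methyltetrahydrofuran-2-yl)hexa-1,3-dien-1-yl]-5,6-dihydroxy-4-(hydroxymethyl)-6-methylcyclohex-2-en-1-one F5. Mild acid (AcOH, THF) should then effect addition–elimination by the C1 hydroxyl with loss of the amine, returning to 25.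

Further compounds
F1 | step 13 | (1S,4S,5R,6S)-5-(tert-butyldimethylsilyloxy)-4-(hydroxymethyl)-3-[(R,E)-5-hydroxy-5-((2R,3S)-3-methyltetrahydrofuran-2-yl)hex-3-en-1-yn-1-yl]-6-methylcyclohex-2-ene-1,6-diol | C[C@H]1CCO[C@H]1[C@](C)(O)/C=C/C#CC1=C[C@H](O)[C@](C)(O)[C@H](O[Si](C)(C)C(C)(C)C)[C@@H]1CO
F2 | step 12 | (5S)-5-[(R)-1-(tert-butyldimethylsilyloxy)-2-oxopropyl]-4-ethynyl-5,6-dihydro-2H-pyran-2-ol | C#CC1=CC(O)OC[C@H]1[C@@H](O[Si](C)(C)C(C)(C)C)C(C)=O
F3 | step 12 | (R,E)-2-[(2R,3S)-3-methyltetrahydrofuran-2-yl]-4-(tributylstannyl)but-3-en-2-ol | C[C@H]1CCO[C@H]1[C@](C)(O)/C=C/[Sn](CCCC)(CCCC)CCCC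
F4 | step 12 | (R,E)-4-iodo-2-[(2R,3S)-3-methyltetrahydrofuran-2-yl]but-3-en-2-ol | C[C@H]1CCO[C@H]1[C@](C)(O)/C=C/I
F5 | step 15 | (4S,5R,6R)-3-[(3E,5R)-2-(diethylamino)-5-hydroxy-5-((2R,3S)-3-methyltetrahydrofuran-2-yl)hexa-1,3-dien-1-yl]-5,6-dihydroxy-4-(hydroxymethyl)-6-methylcyclohex-2-en-1-one | C[C@H]1CCO[C@H]1[C@](C)(O)/C=C/C(N(CC)CC)=CC1=CC(=O)[C@](C)(O)[C@H](O)[C@@H]1CO
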